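**Assumption:** the target has no stereocentre and is achiral, so no stereocontrol is needed; 5-heptylbenzene-1,3-diol and 1,3-dimethoxy-5-pentylbenzene are taken as catalogue chemicals.

**Retrosynthetic overview**
- Target depside acid ← its ring B aldehyde analogue, by a final Pinnick oxidation.
- Depside ester C–O bond (ring A acyl carbon to ring B phenol oxygen) ← ring A salicylaldehyde + ring B 4-hydroxybenzaldehyde, joined by a hydroxyl-directed dehydrogenative C–H aryloxylation (new).
- Ring A aldehyde ← 5-heptylresorcinol by Vilsmeier–Haack formylation and selective 4-O-methylation.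
- Ring B phenol ← olivetol dimethyl ether by thiolate mono-demethylation and para-selective Vilsmeier–Haack formylation.
- No ring is formed: both benzene rings are bought.

**Route**

Step 1
Reactants: 1 5-heptylbenzene-1,3-diol (5-heptylresorcinol)
Product: 3 2-heptyl-4,6-dihydroxybenzaldehyde, via ring A iminium chloride 2 (not isolated)
Conditions: POCl3 (1.3 equiv), DMF, 0 °C to rt; then H2O, 50 °C
Reagents that add atoms: N,N-dimethylformamide, CN(C)C=O; water, O
Why: Vilsmeier–Haack formylation; the chloroiminium ion attacks the resorcinol ortho to one OH and para to the other (next to the alkyl chain, not between the two OH groups), as is established for orcinol and olivetol.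

Step 2
Reactants: 3 2-heptyl-4,6-dihydroxybenzaldehyde
Product: 4 2-heptyl-6-hydroxy-4-methoxybenzaldehyde
Conditions: MeI (1.05 equiv), K2CO3 (1.1 equiv), acetone, rt
Reagents that add atoms: iodomethane, CI
Why: Williamson etherification; the OH para to the formyl group is more acidic and not hydrogen-bonded, so it is methylated while the chelated ortho OH stays free.

Step 3
Reactants: 5 1,3-dimethoxy-5-pentylbenzene (olivetol dimethyl ether)
Product: 6 3-methoxy-5-pentylphenol
Conditions: NaSEt (2.5 equiv), DMF, 140 °C; then 1 M HCl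
Reagents that add atoms: none
Why: SN2 demethylation of an aryl methyl ether by thiolate; the phenoxide formed makes loss of the second methyl group far slower, so the reaction stops at the mono-ether.

Step 4
Reactants: 6 3-methoxy-5-pentylphenol
Product: 8 4-hydroxy-2-methoxy-6-pentylbenzaldehyde, via ring B iminium chloride 7 (not isolated)
Conditions: POCl3 (1.2 equiv), DMF, 0 °C to rt; then H2O, 50 °C
Reagents that add atoms: N,N-dimethylformamide, CN(C)C=O; water, O
Why: Vilsmeier–Haack formylation para to the free OH, which is a stronger para director than OMe (the same preference is seen with 3,5-dimethoxyphenol); the minor chelated ortho-hydroxy isomer is much less polar and is removed on silica.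

Step 5
Reactants: 4 2-heptyl-6-hydroxy-4-methoxybenzaldehyde; 8 4-hydroxy-2-methoxy-6-pentylbenzaldehyde
Product: 9 4-formyl-3-methoxy-5-pentylphenyl 2-heptyl-6-hydroxy-4-methoxybenzoate
Conditions: 8 (1.3 equiv), [Cp*RhCl2]2 (2.5 mol%), AgSbF6 (10 mol%), CsOPiv (30 mol%), Ag2CO3 (1.1 equiv), 4 Å MS, DCE, 60 °C
Reagents that add atoms: none
Why: Proposed new method: hydroxyl-directed dehydrogenative aldehyde C–H aryloxylation; the ortho-phenoxide of 4 binds cationic Cp*Rh (trivalent rhodium) and pivalate-assisted cleavage of the formyl C–H gives the five-membered aroyl–rhodium phenoxide chelate established for salicylaldehydes, the phenoxide of 8 takes the free site, monovalent silver oxidises the complex to tetravalent rhodium and triggers C(acyl)–O reductive elimination, and further monovalent silver returns the catalyst to trivalent rhodium; the formyl group of 8 has no ortho OH, cannot chelate and stays untouched, and the chelating OH of 4 cannot close onto its own acyl group (four-membered ring); closest known reaction type: Cp*Rh-catalysed hydroxyl-directed aldehydic C–H amidation and annulation of salicylaldehydes, together with acyl–aryloxide reductive elimination in palladium-catalysed aryloxycarbonylation.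

Step 6
Reactants: 9 4-formyl-3-methoxy-5-pentylphenyl 2-heptyl-6-hydroxy-4-methoxybenzoate
Product: 10 4-[(2-heptyl-6-hydroxy-4-methoxybenzoyl)oxy]-2-methoxy-6-pentylbenzoic acid
Conditions: NaClO2 (3 equiv), NaH2PO4 (3 equiv), 2-methyl-2-butene (20 equiv), t-BuOH/THF/H2O, 0 °C to rt
Reagents that add atoms: sodium chlorite, [Na+].[O-]Cl=O
Why: Pinnick (Lindgren) oxidation; chlorous acid oxidises only the aldehyde at about pH 4, where the aryl ester is stable, and 2-methyl-2-butene removes HOCl before it can chlorinate ring A.

**Compound list**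

1 | 5-heptylbenzene-1,3-diol (5-heptylresorcinol) | CCCCCCCc1cc(O)cc(O)c1 | starting material
2 | ring A iminium chloride, [(2-heptyl-4,6-dihydroxyphenyl)methylidene]dimethylammonium chloride | CCCCCCCc1cc(O)cc(O)c1C=[N+](C)C.[Cl-] | intermediate
3 | 2-heptyl-4,6-dihydroxybenzaldehyde | CCCCCCCc1cc(O)cc(O)c1C=O | intermediate
4 | 2-heptyl-6-hydroxy-4-methoxybenzaldehyde | CCCCCCCc1cc(OC)cc(O)c1C=O | intermediate
5 | 1,3-dimethoxy-5-pentylbenzene (olivetol dimethyl ether) | CCCCCc1cc(OC)cc(OC)c1 | starting material
6 | 3-methoxy-5-pentylphenol | CCCCCc1cc(O)cc(OC)c1 | intermediate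
7 | ring B iminium chloride, [(4-hydroxy-2-methoxy-6-pentylphenyl)methylidene]dimethylammonium chloride | CCCCCc1cc(O)cc(OC)c1C=[N+](C)C.[Cl-] | intermediate
8 | 4-hydroxy-2-methoxy-6-pentylbenzaldehyde | CCCCCc1cc(O)cc(OC)c1C=O | intermediate
9 | 4-formyl-3-methoxy-5-pentylphenyl 2-heptyl-6-hydroxy-4-methoxybenzoate | CCCCCCCc1cc(OC)cc(O)c1C(=O)Oc1cc(CCCCC)c(C=O)c(OC)c1 | intermediate
10 | 4-[(2-heptyl-6-hydroxy-4-methoxybenzoyl)oxy]-2-methoxy-6-pentylbenzoic acid | CCCCCCCc1cc(OC)cc(O)c1C(=O)Oc1cc(CCCCC)c(C(=O)O)c(OC)c1 | target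

**Step count**

Total steps: 6. Longest linear sequence: 4 steps (steps 3, 4, 5, 6 from 5; equally steps 1, 2, 5, 6 from 1).

**Three steps most likely to fail**

Step 5 (the proposed new coupling). The aroyl–rhodium intermediate may lose CO, the C(acyl)–O reductive elimination may be slow, or the OH of a second molecule of 4 may compete with 8 as the nucleophile. The fallback uses known chemistry, sets out from 4 and comes back at 9. Aldehyde 4 is oxidised with NaClO2, NaH2PO4 and 2-methyl-2-butene to 2-heptyl-6-hydroxy-4-methoxybenzoic acid F6. Treating this acid with trifluoroacetic anhydride in toluene at rt gives 2-heptyl-6-hydroxy-4-methoxybenzoic trifluoroacetic anhydride F7, which is not isolated and acylates the phenol OH of 8 in the same flask to give 9 (the classical mixed-anhydride depside esterification).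

Step 4 (para against ortho formylation). If too much of the ortho-hydroxy isomer forms, the fallback sets out from 5 and comes back at 8. Both methyl ethers of 5 are cleaved with BBr3 (CH2Cl2, −78 °C to rt) to 5-pentylbenzene-1,3-diol F1. Vilsmeier–Haack formylation (POCl3, DMF, then water) passes through [(2,4-dihydroxy-6-pentylphenyl)methylidene]dimethylammonium chloride F2, not isolated, and gives 2,4-dihydroxy-6-pentylbenzaldehyde F3; here only one regioisomer is possible next to the chain. The free 4-OH is benzylated selectively (BnBr 1.05 equiv, K2CO3, acetone, rt) to 4-(benzyloxy)-2-hydroxy-6-pentylbenzaldehyde F4. The chelated 2-OH is then methylated (MeI, K2CO3, DMF, 50 °C) to 4-(benzyloxy)-2-methoxy-6-pentylbenzaldehyde F5. Hydrogenolysis (H2, 10% Pd/C, EtOAc, rt, stopped after one equivalent) gives 8.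

Step 6 (chlorination of the electron-rich ring A or loss of the aryl ester on the full depside). The fallback moves the oxidation ahead of the coupling, sets out from 8 (with acid F6 made from 4 as above) and comes back at 10. Aldehyde 8 is oxidised (NaClO2, NaH2PO4, 2-methyl-2-butene) to 4-hydroxy-2-methoxy-6-pentylbenzoic acid F8. Its carboxylate is alkylated (BnBr, KHCO3, DMF, rt) to benzyl 4-hydroxy-2-methoxy-6-pentylbenzoate F9. F9 is acylated with 2-heptyl-6-hydroxy-4-methoxybenzoic acid F6 through the mixed anhydride 2-heptyl-6-hydroxy-4-methoxybenzoic trifluoroacetic anhydride F7 (trifluoroacetic anhydride, toluene, rt) to give benzyl 4-[(2-heptyl-6-hydroxy-4-methoxybenzoyl)oxy]-2-methoxy-6-pentylbenzoate F10. Hydrogenolysis of the benzyl ester (H2, 10% Pd/C, EtOAc, rt) gives 10.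

**Further compounds**

F1 | step 4 | 5-pentylbenzene-1,3-diol | CCCCCc1cc(O)cc(O)c1
F2 | step 4 | [(2,4-dihydroxy-6-pentylphenyl)methylidene]dimethylammonium chloride | CCCCCc1cc(O)cc(O)c1C=[N+](C)C.[Cl-]
F3 | step 4 | 2,4-dihydroxy-6-pentylbenzaldehyde | CCCCCc1cc(O)cc(O)c1C=O
F4 | step 4 | 4-(benzyloxy)-2-hydroxy-6-pentylbenzaldehyde | CCCCCc1cc(OCc2ccccc2)cc(O)c1C=O
F5 | step 4 | 4-(benzyloxy)-2-methoxy-6-pentylbenzaldehyde | CCCCCc1cc(OCc2ccccc2)cc(OC)c1C=O
F6 | step 5 | 2-heptyl-6-hydroxy-4-methoxybenzoic acid | CCCCCCCc1cc(OC)cc(O)c1C(=O)O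
F7 | step 5 | 2-heptyl-6-hydroxy-4-methoxybenzoic trifluoroacetic anhydride | CCCCCCCc1cc(OC)cc(O)c1C(=O)OC(=O)C(F)(F)F
F8 | step 6 | 4-hydroxy-2-methoxy-6-pentylbenzoic acid | CCCCCc1cc(O)cc(OC)c1C(=O)O
F9 | step 6 | benzyl 4-hydroxy-2-methoxy-6-pentylbenzoate | CCCCCc1cc(O)cc(OC)c1C(=O)OCc1ccccc1
F10 | step 6 | benzyl 4-[(2-heptyl-6-hydroxy-4-methoxybenzoyl)oxy]-2-methoxy-6-pentylbenzoate | CCCCCCCc1cc(OC)cc(O)c1C(=O)Oc1cc(CCCCC)c(C(=O)OCc2ccccc2)c(OC)c1
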